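**Plan**
- Cuts: the O–Si bond at the carbinol. The CH=C(CHO) double bond, giving an allyl-bearing anhydride and a 2-alkylacrolein; the acrolein is cut again at the CH2–CH2 bond next to farnesyl C1. The anhydride C–O–C, back to the isomeric trans γ-lactone acid. The carbinol–CH2 bond (allylsilane). The two bonds of a cyclopropane.
- Enabling feature: the carbinol carbon, the ring CH and the anhydride C=O on that CH are C3, C4 and C5 of methyl 2-furoate. The ring CH2 and its C=O are the carbene carbon and the carboxyl carbon of ethyl diazoacetate. Furan C2 and its ester leave as oxalate.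
- Forward order: cyclopropane fused onto the furan (step 1), dihydrofuran ring cut by ozone, allyl group added, cyclopropane opened with closure of the γ-lactone, lactone exchanged for the five-membered anhydride, farnesyl-derived chain joined, silyl group removed.
- Stereochemistry: the copper bis(oxazoline) catalyst fixes the ring CH (S in the target). That centre steers the Felkin–Anh allylation to the (R)-carbinol, which is read out as the trans lactone. The E enal geometry arises in the metathesis, and the two E trisubstituted olefins come with farnesyl bromide.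

Key step: step 1

Assumption: the ligand made from L-valinol, (S,S), is taken to lead to the (1S,5S,6S) adduct. The (R,R) ligand from D-valinol is therefore used for the (1R,5R,6R) series required here. If the sense were the opposite, the other commercial ligand antipode would be used and nothing else would change.

Step 1
Reactants: 1 methyl furan-2-carboxylate; 2 ethyl diazoacetate
Product: 3 6-ethyl 3-methyl (1R,5R,6R)-2-oxabicyclo[3.1.0]hex-3-ene-3,6-dicarboxylate (exo ester)
Conditions: Cu(OTf)2 (1 mol %), (R,R)-iPr-box = 2,2'-(propane-2,2-diyl)bis[(4R)-4-isopropyl-4,5-dihydrooxazole] (1.2 mol %), PhNHNH2 (1 mol %), 1 in excess, CH2Cl2, 0 °C, slow addition of 2; recrystallisation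
Reagents that add atoms: none
Why: Phenylhydrazine reduces Cu(OTf)2 to monovalent copper, whose bis(oxazoline) complex takes N2 out of 2 and passes the resulting electrophilic carbene to C4=C5 of 1 in a concerted, asynchronous (2+1) cycloaddition, the closest known reaction type being the copper bis(oxazoline) catalysed asymmetric cyclopropanation of 2-furoates and related electron-rich heteroarenes. The cyclopropane closes by suprafacial formation of both new C–C bonds (carbene carbon to furan C4 and to furan C5) in one event, a cheletropic-type closure that makes the ring fusion necessarily cis. Site selectivity is required and is secured by the ester on furan C2, which drains C2=C3 and leaves C4=C5 as the more nucleophilic, enol-ether-like bond. The exo position of CO2Et at C6 is controlled by steric avoidance between this ester and the furan ring in the approach to the copper carbene. The configurations at C1 and C5 are controlled by the twofold-symmetric (R,R) ligand, whose isopropyl groups leave only one enantioface of the furan bond accessible, and recrystallisation of 3 should upgrade the enantiomeric purity. C5 of 3 is the future ring CH of the anhydride and the C5–C6 bond its CH–CH2 bond, whereas the C1–C6 bond is made only to be broken again in step 4.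

Step 2
Reactants: 3 6-ethyl 3-methyl (1R,5R,6R)-2-oxabicyclo[3.1.0]hex-3-ene-3,6-dicarboxylate
Product: 5 methyl (1R,2R,3R)-2-(ethoxycarbonyl)-3-formylcyclopropyl oxalate, via secondary ozonide 4 (not isolated)
Conditions: O3, CH2Cl2, −78 °C; then Me2S, −78 °C to rt
Reagents that add atoms: ozone [O-][O+]=O
Why: Ozonolysis (Criegee mechanism) of the only C=C bond with reductive work-up cuts the dihydrofuran ring, leaving furan C3 as the formyl group and furan C2 as a methyl oxalyl ester on the cyclopropanol oxygen, without touching the three stereocentres.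

Step 3
Reactants: 5 methyl (1R,2R,3R)-2-(ethoxycarbonyl)-3-formylcyclopropyl oxalate; 6 allyltrimethylsilane
Product: 7 methyl (1R,2R,3S)-2-(ethoxycarbonyl)-3-[(1R)-1-hydroxybut-3-enyl]cyclopropyl oxalate
Conditions: BF3·OEt2 (1.1 equiv), CH2Cl2, −78 °C; aqueous work-up
Reagents that add atoms: none
Why: In this Hosomi–Sakurai allylation through an open transition state the BF3-bound aldehyde sits in a bisected conformation and is attacked in the Felkin–Anh sense, anti to the ring bond leading to the oxalyloxy-bearing carbon, so that the adjacent cyclopropane centre sets the new (R)-carbinol while the low temperature keeps the donor-acceptor cyclopropane closed.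

Step 4
Reactants: 7 methyl (1R,2R,3S)-2-(ethoxycarbonyl)-3-[(1R)-1-hydroxybut-3-enyl]cyclopropyl oxalate
Product: 10 (2R,3S)-2-allyl-5-oxooxolane-3-carbaldehyde, via free cyclopropanol 8 (not isolated), via ring-opened hydroxy aldehyde ester 9 (not isolated)
Conditions: Ba(OH)2·8H2O (1 equiv), MeOH, 0 °C
Reagents that add atoms: none
Why: Base strips off the oxalyl group, the cyclopropanolate donor and the vicinal ester acceptor then break exactly the bond between their two carbons by retro-aldol ring opening, and the carbinol lactonises 5-exo-trig onto the freed CH2CO2Et arm to the thermodynamically preferred trans-disubstituted γ-butyrolactone with both stereocentres retained.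

Step 5
Reactants: 10 (2R,3S)-2-allyl-5-oxooxolane-3-carbaldehyde
Product: 11 (2R,3S)-2-allyl-5-oxooxolane-3-carboxylic acid
Conditions: NaClO2, NaH2PO4, 2-methyl-2-butene, t-BuOH/H2O, 0 °C to rt
Reagents that add atoms: sodium chlorite [Na+].[O-]Cl=O
Why: The Pinnick oxidation works at buffered, weakly acidic pH, so the epimerisable aldehyde is oxidised without enolisation, and the trisubstituted scavenger olefin intercepts HOCl faster than the monosubstituted allyl group.

Step 6
Reactants: 11 (2R,3S)-2-allyl-5-oxooxolane-3-carboxylic acid
Product: 13 bis(triethylsilyl) (2S)-2-[(1R)-1-(triethylsilyloxy)but-3-enyl]butanedioate, via dipotassium hydroxy dicarboxylate 12 (not isolated)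
Conditions: KOH (2.1 equiv), THF/H2O, rt; evaporation, toluene azeotrope; then Et3SiCl (4 equiv), imidazole (5 equiv), DMF, 0 °C to rt; pentane extraction, used crude
Reagents that add atoms: potassium hydroxide [K+].[OH-]; chlorotriethylsilane CC[Si](Cl)(CC)CC
Why: Saponification opens the lactone to a dicarboxylate that cannot relactonise while it stays a salt, and exhaustive imidazole-promoted silylation, the usual way of trapping ring-opened γ-lactones, caps the alcohol and both carboxylates without touching the non-acidic α-CH of the carboxylate.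

Step 7
Reactants: 13 bis(triethylsilyl) (2S)-2-[(1R)-1-(triethylsilyloxy)but-3-enyl]butanedioate
Product: 15 (3S)-3-[(1R)-1-(triethylsilyloxy)but-3-enyl]oxolane-2,5-dione, via mono acid chloride 14 (not isolated)
Conditions: (COCl)2 (1.05 equiv), DMF (cat.), CH2Cl2, 0 °C to rt; bulb-to-bulb distillation or rapid filtration through dry silica
Reagents that add atoms: none
Why: Silyl esters are converted by oxalyl chloride and catalytic DMF (Vilsmeier-type activation) into acid chlorides under neutral conditions, and the neighbouring silyl carboxylate then attacks the acyl chloride 5-exo-trig with loss of Et3SiCl to close the succinic anhydride, while the hindered secondary silyl ether stays in place.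

Step 8
Reactants: 16 2-methylprop-2-en-1-ol; 17 (2E,6E)-farnesyl bromide
Product: 19 (5E,9E)-6,10,14-trimethyl-2-methylidenepentadeca-5,9,13-trien-1-ol, via dilithiated methallyl alcohol 18 (not isolated)
Conditions: 16, n-BuLi (2.1 equiv), TMEDA, Et2O/hexane, 0 °C to rt; then 17, THF, −78 °C to rt; H2O
Reagents that add atoms: none
Why: Allylic metalation of the lithium alkoxide gives an allyl anion with two equivalent CH2 termini, and its SN2 alkylation by the primary allylic bromide forms the CH2–CH2 bond of the 1,5-diene with both E olefins retained.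

Step 9
Reactants: 19 (5E,9E)-6,10,14-trimethyl-2-methylidenepentadeca-5,9,13-trien-1-ol
Product: 20 (5E,9E)-6,10,14-trimethyl-2-methylidenepentadeca-5,9,13-trienal
Conditions: activated MnO2 (excess), CH2Cl2, rt; used without storage
Reagents that add atoms: none
Why: The MnO2 oxidation of allylic alcohols is neutral and stops at the aldehyde, so the isolated trisubstituted olefins and the polymerisation-prone 2-alkylacrolein unit should be left intact.

Step 10
Reactants: 15 (3S)-3-[(1R)-1-(triethylsilyloxy)but-3-enyl]oxolane-2,5-dione; 20 (5E,9E)-6,10,14-trimethyl-2-methylidenepentadeca-5,9,13-trienal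
Product: 21 (3S)-3-[(1R,3E,7E,11E)-4-formyl-8,12,16-trimethyl-1-(triethylsilyloxy)heptadeca-3,7,11,15-tetraenyl]oxolane-2,5-dione
Conditions: second-generation Hoveyda–Grubbs catalyst, (H2IMes)Cl2Ru(=CH-2-iPrOC6H4) (5 mol % in two portions), 15 (2 equiv), 20 (1 equiv), CH2Cl2, 40 °C, argon purge; recovered 15 and its homodimer are resubmitted
Reagents that add atoms: none
Why: This is an olefin cross-metathesis of a fast-initiating monosubstituted olefin with an electron-poor 1,1-disubstituted olefin, as known for methacrolein and 2-ethylacrolein, in which the conjugated trisubstituted enal is a metathesis-inert end point formed as the E isomer (formyl trans to the carbinol chain), the internal trisubstituted olefins are too hindered to react, and the excess of 15 keeps the ruthenium methylidene occupied and away from the isopropylidene end.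

Step 11
Reactants: 21 (3S)-3-[(1R,3E,7E,11E)-4-formyl-8,12,16-trimethyl-1-(triethylsilyloxy)heptadeca-3,7,11,15-tetraenyl]oxolane-2,5-dione
Product: 22 (3S)-3-[(1R,3E,7E,11E)-4-formyl-1-hydroxy-8,12,16-trimethylheptadeca-3,7,11,15-tetraenyl]oxolane-2,5-dione
Conditions: Et3N·3HF (3 equiv), MeCN/CH2Cl2, 0 °C; dilution with Et2O, brief wash with ice-cold pH 5 buffer, rapid filtration through silica
Reagents that add atoms: none
Why: Fluoride-driven desilylation (formation of the strong Si–F bond) removes the labile secondary triethylsilyl ether under weakly acidic, water-free conditions without unprotonated amine, which should spare anhydride, enal and olefins, and intramolecular acyl transfer to the freed hydroxyl would have to pass through a strained 2,6-dioxabicyclo[2.2.1]heptane tetrahedral intermediate.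

**Compound list**
1 | methyl furan-2-carboxylate | COC(=O)c1ccco1 | starting material
2 | ethyl diazoacetate | CCOC(=O)C=[N+]=[N-] | starting material
3 | 6-ethyl 3-methyl (1R,5R,6R)-2-oxabicyclo[3.1.0]hex-3-ene-3,6-dicarboxylate | COC(=O)C1=C[C@@H]2[C@@H](C(=O)OCC)[C@@H]2O1 | intermediate
4 | secondary ozonide of 3 (the two acetal carbons are not defined and are lost again) | COC(=O)C12OOC(O1)[C@@H]1[C@@H](C(=O)OCC)[C@@H]1O2 | intermediate
5 | methyl (1R,2R,3R)-2-(ethoxycarbonyl)-3-formylcyclopropyl oxalate | O=C[C@@H]1[C@@H](C(=O)OCC)[C@@H]1OC(=O)C(=O)OC | intermediate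
6 | allyltrimethylsilane | C=CC[Si](C)(C)C | starting material
7 | methyl (1R,2R,3S)-2-(ethoxycarbonyl)-3-[(1R)-1-hydroxybut-3-enyl]cyclopropyl oxalate | C=CC[C@@H](O)[C@@H]1[C@@H](C(=O)OCC)[C@@H]1OC(=O)C(=O)OC | intermediate
8 | ethyl (1R,2R,3S)-2-hydroxy-3-[(1R)-1-hydroxybut-3-enyl]cyclopropane-1-carboxylate | C=CC[C@@H](O)[C@@H]1[C@@H](C(=O)OCC)[C@@H]1O | intermediate
9 | ethyl (3S,4R)-3-formyl-4-hydroxyhept-6-enoate | C=CC[C@@H](O)[C@@H](C=O)CC(=O)OCC | intermediate
10 | (2R,3S)-2-allyl-5-oxooxolane-3-carbaldehyde | C=CC[C@H]1OC(=O)C[C@@H]1C=O | intermediate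
11 | (2R,3S)-2-allyl-5-oxooxolane-3-carboxylic acid | C=CC[C@H]1OC(=O)C[C@@H]1C(=O)O | intermediate
12 | dipotassium (2S)-2-[(1R)-1-hydroxybut-3-enyl]butanedioate | C=CC[C@@H](O)[C@@H](C(=O)[O-])CC(=O)[O-].[K+].[K+] | intermediate
13 | bis(triethylsilyl) (2S)-2-[(1R)-1-(triethylsilyloxy)but-3-enyl]butanedioate | C=CC[C@@H](O[Si](CC)(CC)CC)[C@@H](C(=O)O[Si](CC)(CC)CC)CC(=O)O[Si](CC)(CC)CC | intermediate
14 | triethylsilyl (2S,3R)-2-(2-chloro-2-oxoethyl)-3-(triethylsilyloxy)hex-5-enoate | C=CC[C@@H](O[Si](CC)(CC)CC)[C@@H](C(=O)O[Si](CC)(CC)CC)CC(=O)Cl | intermediate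
15 | (3S)-3-[(1R)-1-(triethylsilyloxy)but-3-enyl]oxolane-2,5-dione | C=CC[C@@H](O[Si](CC)(CC)CC)[C@@H]1CC(=O)OC1=O | intermediate
16 | 2-methylprop-2-en-1-ol | C=C(C)CO | starting material
17 | (2E,6E)-farnesyl bromide | CC(C)=CCC/C(C)=C/CC/C(C)=C/CBr | starting material
18 | dilithiated methallyl alcohol | [Li]CC(=C)CO[Li] | intermediate
19 | (5E,9E)-6,10,14-trimethyl-2-methylidenepentadeca-5,9,13-trien-1-ol | CC(C)=CCC/C(C)=C/CC/C(C)=C/CCC(=C)CO | intermediate
20 | (5E,9E)-6,10,14-trimethyl-2-methylidenepentadeca-5,9,13-trienal | CC(C)=CCC/C(C)=C/CC/C(C)=C/CCC(=C)C=O | intermediate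
21 | O-triethylsilyl derivative of the target | CC(C)=CCC/C(C)=C/CC/C(C)=C/CC/C(C=O)=C\C[C@@H](O[Si](CC)(CC)CC)[C@@H]1CC(=O)OC1=O | intermediate
22 | (3S)-3-[(1R,3E,7E,11E)-4-formyl-1-hydroxy-8,12,16-trimethylheptadeca-3,7,11,15-tetraenyl]oxolane-2,5-dione | CC(C)=CCC/C(C)=C/CC/C(C)=C/CC/C(C=O)=C\C[C@@H](O)[C@@H]1CC(=O)OC1=O | target

Total step count: 11. Longest linear sequence: 9 (steps 1 to 7, 10 and 11).

**Steps most likely to fail**

Step 10 is most at risk.
- What may go wrong: the propagating ruthenium alkylidene may also attack the isopropylidene end of the farnesyl tail, causing loss of isobutene, scrambling of the tail and self-metathesis of 20. The coupling may also stall at homodimerisation of 15, because the 1,1-disubstituted acceptor olefin cannot be used in large excess.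
- Fallback: carbonyl olefination replaces metathesis. It sets out from 15 and 17 and comes back to the route at 21.
- From 15: ozone in CH2Cl2 at −78 °C would turn the vinyl group into the terminal ozonide F1. PPh3 reduces this to (3R)-3-[(3S)-2,5-dioxooxolan-3-yl]-3-(triethylsilyloxy)propanal F2.
- From 17: alkylation with the lithium enolate of ethyl acetate (LDA, THF, −78 °C) would give ethyl (4E,8E)-5,9,13-trimethyltetradeca-4,8,12-trienoate F3. LiAlH4 reduces it to (4E,8E)-5,9,13-trimethyltetradeca-4,8,12-trien-1-ol F4. I2, PPh3 and imidazole convert that into (6E,10E)-14-iodo-2,6,10-trimethyltetradeca-2,6,10-triene F5, and heating with PPh3 in MeCN gives the phosphonium iodide F6.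
- Ylide: NaHMDS would give the non-stabilised ylide F7. Its C-formylation with ethyl formate, in the presence of a second equivalent of base, leads to (5E,9E)-6,10,14-trimethyl-2-(triphenylphosphoranylidene)pentadeca-5,9,13-trienal F8.
- Union: a Wittig reaction of F2 with F8 in benzene at about 50 °C should be E-selective, as is usual for 2-(triphenylphosphoranylidene)alkanals. It should also be much faster at the aldehyde than at the anhydride, and it should give 21 without any catalyst that can touch the tail olefins.

Step 11 comes second.
- What may go wrong: the anhydride may be opened by adventitious water or fluoride and then lactonise onto the freed hydroxyl. The polyene may undergo acid-induced cyclisation. The δ-oxygen substituent of the enal may be lost by vinylogous elimination.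
- Fallback: the order of events is changed. It sets out from 15 and comes back at 22.
- Sequence: 15 is desilylated first with Et3N·3HF to (3S)-3-[(1R)-1-hydroxybut-3-enyl]oxolane-2,5-dione F9. This small compound has no enal or polyene, so its lifetime can be tested and it can be purified by crystallisation. The cross-metathesis of F9 with 20 under the conditions of step 10, which tolerates free homoallylic alcohols, then becomes the last step. It is neutral and aprotic and gives 22 directly.

Step 6 comes third.
- What may go wrong: relactonisation may outrun O-silylation, because the first-formed silyl ester acts as an acyl donor towards the γ-hydroxyl. The material then falls back to 11.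
- Fallback: the carbinol is capped before the cyclopropane is opened, so that no lactone ever forms. It sets out from 7 and comes back at 15.
- Sequence: Et3SiOTf and 2,6-lutidine (CH2Cl2, −78 °C) would give the triethylsilyl ether of the allylation product F10. Catalytic K2CO3 in MeOH at 0 °C removes the oxalyl group by methanolysis and triggers the same retro-aldol ring opening, giving ethyl (3S,4R)-3-formyl-4-(triethylsilyloxy)hept-6-enoate F11. Pinnick oxidation gives (2S,3R)-2-(2-ethoxy-2-oxoethyl)-3-(triethylsilyloxy)hex-5-enoic acid F12. LiOH in THF/H2O, followed by acidification to pH 4, gives (2S)-2-[(1R)-1-(triethylsilyloxy)but-3-enyl]butanedioic acid F13, and DCC in CH2Cl2 dehydrates it to 15.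
- Caveat: this path gives up the thermodynamic safeguard of the trans lactone. Contact with base must therefore be short, to avoid epimerisation and β-elimination at the aldehyde stage.

**Further compounds**
F1 | step 10 | terminal ozonide of 15 | C1OOC(O1)C[C@@H](O[Si](CC)(CC)CC)[C@@H]1CC(=O)OC1=O
F2 | step 10 | (3R)-3-[(3S)-2,5-dioxooxolan-3-yl]-3-(triethylsilyloxy)propanal | O=CC[C@@H](O[Si](CC)(CC)CC)[C@@H]1CC(=O)OC1=O
F3 | step 10 | ethyl (4E,8E)-5,9,13-trimethyltetradeca-4,8,12-trienoate | CC(C)=CCC/C(C)=C/CC/C(C)=C/CCC(=O)OCC
F4 | step 10 | (4E,8E)-5,9,13-trimethyltetradeca-4,8,12-trien-1-ol | CC(C)=CCC/C(C)=C/CC/C(C)=C/CCCO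
F5 | step 10 | (6E,10E)-14-iodo-2,6,10-trimethyltetradeca-2,6,10-triene | CC(C)=CCC/C(C)=C/CC/C(C)=C/CCCI
F6 | step 10 | [(4E,8E)-5,9,13-trimethyltetradeca-4,8,12-trienyl]triphenylphosphonium iodide | CC(C)=CCC/C(C)=C/CC/C(C)=C/CCC[P+](c1ccccc1)(c1ccccc1)c1ccccc1.[I-]
F7 | step 10 | [(4E,8E)-5,9,13-trimethyltetradeca-4,8,12-trienylidene]triphenylphosphorane | CC(C)=CCC/C(C)=C/CC/C(C)=C/CCC=P(c1ccccc1)(c1ccccc1)c1ccccc1
F8 | step 10 | (5E,9E)-6,10,14-trimethyl-2-(triphenylphosphoranylidene)pentadeca-5,9,13-trienal | CC(C)=CCC/C(C)=C/CC/C(C)=C/CCC(C=O)=P(c1ccccc1)(c1ccccc1)c1ccccc1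
F9 | step 11 | (3S)-3-[(1R)-1-hydroxybut-3-enyl]oxolane-2,5-dione | C=CC[C@@H](O)[C@@H]1CC(=O)OC1=O
F10 | step 6 | methyl (1R,2R,3R)-2-(ethoxycarbonyl)-3-[(1R)-1-(triethylsilyloxy)but-3-enyl]cyclopropyl oxalate | C=CC[C@@H](O[Si](CC)(CC)CC)[C@@H]1[C@@H](C(=O)OCC)[C@@H]1OC(=O)C(=O)OC
F11 | step 6 | ethyl (3S,4R)-3-formyl-4-(triethylsilyloxy)hept-6-enoate | C=CC[C@@H](O[Si](CC)(CC)CC)[C@@H](C=O)CC(=O)OCC
F12 | step 6 | (2S,3R)-2-(2-ethoxy-2-oxoethyl)-3-(triethylsilyloxy)hex-5-enoic acid | C=CC[C@@H](O[Si](CC)(CC)CC)[C@@H](C(=O)O)CC(=O)OCC
F13 | step 6 | (2S)-2-[(1R)-1-(triethylsilyloxy)but-3-enyl]butanedioic acid | C=CC[C@@H](O[Si](CC)(CC)CC)[C@@H](C(=O)O)CC(=O)O
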